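Ring B is disconnected across C1'–C6' and C2'–C3'. Its four adjacent brominated carbons C3'–C6' become a perbrominated diene, and the oxygen-bearing pair C1' (diaryl ether O) and C2' (OH) becomes a two-carbon dienophile at the carboxylic acid oxidation level. In one operation, tetrabromothiophene 1,1-dioxide and the bis(trimethylsilyl) ketene acetal of (2-methoxyphenoxy)acetic acid undergo an inverse-electron-demand [4+2] cycloaddition. Loss of SO2 and trimethylsilanol should then deliver the fully substituted arene with both oxygens and all four bromines in place. The precursor is an ArO–CH=C(OSiMe3)2 alkene (Ar = 2-methoxyphenyl) that already carries ring A. Demethylation and phenol-directed dibromination of ring A finish the synthesis.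

Key step: step 3

Remark: the target has no stereocentre and its diaryl ether bonds rotate freely, so it is achiral and no enantiocontrol is required. The structures of the key-step precursor and product were checked against the target and needed no correction.

Step 1
Reactants: 1 2,3,4,5-tetrabromothiophene
Product: 3 2,3,4,5-tetrabromothiophene 1,1-dioxide, via tetrabromothiophene 1-oxide 2 (not isolated)
Conditions: H2O2 (50% aq.), (CF3CO)2O, CH2Cl2, 0 °C → rt
Reagents that add atoms: trifluoroperacetic acid OOC(=O)C(F)(F)F, generated in situ from hydrogen peroxide OO and trifluoroacetic anhydride O=C(OC(=O)C(F)(F)F)C(F)(F)F; it delivers both sulfone oxygens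
Why: Peracid S-oxidation of a thiophene to its 1,1-dioxide; the non-aromatic S-oxide 2 is oxidized faster than 1, and full bromine substitution should suppress the self-dimerization typical of less substituted thiophene dioxides.

Step 2
Reactants: 4 (2-methoxyphenoxy)acetic acid
Product: 6 2-(2-methoxyphenoxy)-1,1-bis(trimethylsilyloxy)ethene, via dilithium enediolate 5 (not isolated)
Conditions: LDA (2.2 equiv, commercial solution), THF, −78 → 0 °C; TMSCl (2.5 equiv), −78 °C → rt; pentane, filtration under Ar, short-path distillation
Reagents that add atoms: chlorotrimethylsilane C[Si](C)(C)Cl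
Why: Ainsworth-type preparation of a bis(silyl) ketene acetal: double deprotonation gives the carboxylic acid enediolate (the α-aryloxy group offers no β-leaving group), and the hard silyl chloride should silylate both oxygens.

Step 3
Reactants: 3 2,3,4,5-tetrabromothiophene 1,1-dioxide; 6 2-(2-methoxyphenoxy)-1,1-bis(trimethylsilyloxy)ethene
Product: 9 [2,3,4,5-tetrabromo-6-(2-methoxyphenoxy)phenoxy]trimethylsilane, via thiabicyclic sulfone cycloadduct 7 (not isolated), via bis(silyloxy)cyclohexadiene 8 (not isolated)
Conditions: 6 (1.2 equiv), dry toluene, 0 °C → rt, then 80 °C; evaporation of volatiles, no aqueous work-up, crude 9 used directly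
Reagents that add atoms: none
Why: The LUMO-lowered sulfone diene 3 and the HOMO-raised ketene acetal 6 should combine in a concerted, asynchronous inverse-electron-demand Diels–Alder reaction in which the nucleophilic CH(OAr) carbon bonds first, so that C1'–C6' and C2'–C3' both form and ring B closes by suprafacial [4+2] cycloaddition to give 7. Cheletropic loss of SO2 from the 7-thiabicyclo[2.2.1]heptene dioxide gives cyclohexadiene 8, whose ketal carbon ionizes to a silyloxy-stabilized cyclohexadienyl cation (or eliminates directly) and loses the adjacent proton, expelling trimethylsilanol to give arene 9. The closest known chemistry is the benzannulation of tetrahalothiophene 1,1-dioxides with alkenes and enol ethers by cycloaddition, SO2 extrusion and β-elimination, together with the aromatization of ketene acetal adducts of electron-poor dienes by loss of ROH. No stereocentre survives, since the sp3 centres of 7 and 8 are erased on aromatization, so endo/exo selectivity is irrelevant. Regiochemistry cannot arise because 3 is symmetric; the step needs chemoselectivity for cycloaddition over conjugate addition with bromide loss, which the nonpolar solvent and neutral anhydrous conditions favour, and elimination toward the C2' oxygen, which is assured because the only ring hydrogen sits on C1' and the only leaving groups β to it are the two silyloxy groups on C2'.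

Step 4
Reactants: 9 [2,3,4,5-tetrabromo-6-(2-methoxyphenoxy)phenoxy]trimethylsilane
Product: 11 3,4,5,6-tetrabromo-2-(2-hydroxyphenoxy)phenol, via bis(dibromoboryl) diether 10 (not isolated)
Conditions: BBr3 (3 equiv), CH2Cl2, −78 °C → rt; then H2O, 0 °C
Reagents that add atoms: none
Why: Lewis acid ether cleavage: BBr3 complexes the methoxy oxygen and bromide displaces the methyl group (SN2), the O–Si bond is exchanged for O–B, and hydrolysis frees both phenols, while the diaryl ether and the aryl bromides are inert to BBr3; any 9 already desilylated converges on the same product.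

Step 5
Reactants: 11 3,4,5,6-tetrabromo-2-(2-hydroxyphenoxy)phenol
Product: 13 3,4,5,6-tetrabromo-2-(3,5-dibromo-2-hydroxyphenoxy)phenol, via para-monobromide 12 (not isolated)
Conditions: Br2 (2.05 equiv), AcOH, rt; aq. Na2S2O3
Reagents that add atoms: bromine BrBr
Why: Electrophilic aromatic bromination directed by the free ring A hydroxyl, first para and then ortho; ring B has no free position and its electron-poor aryloxy oxygen is a much weaker director, so substitution should stop at the 3,5-dibromo-2-hydroxyphenoxy pattern.

Compound list
1 | 2,3,4,5-tetrabromothiophene | Brc1sc(Br)c(Br)c1Br | starting material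
2 | 2,3,4,5-tetrabromothiophene 1-oxide | O=S1C(Br)=C(Br)C(Br)=C1Br | intermediate (not isolated)
3 | 2,3,4,5-tetrabromothiophene 1,1-dioxide | O=S1(=O)C(Br)=C(Br)C(Br)=C1Br | intermediate
4 | (2-methoxyphenoxy)acetic acid | COc1ccccc1OCC(=O)O | starting material
5 | dilithium 2-(2-methoxyphenoxy)ethene-1,1-diolate | [Li+].[Li+].COc1ccccc1OC=C([O-])[O-] | intermediate (not isolated)
6 | 2-(2-methoxyphenoxy)-1,1-bis(trimethylsilyloxy)ethene | COc1ccccc1OC=C(O[Si](C)(C)C)O[Si](C)(C)C | intermediate
7 | 1,2,3,4-tetrabromo-5-(2-methoxyphenoxy)-6,6-bis(trimethylsilyloxy)-7-thiabicyclo[2.2.1]hept-2-ene 7,7-dioxide (racemic; configuration at C5 uncontrolled and erased in the same step) | COc1ccccc1OC1C(O[Si](C)(C)C)(O[Si](C)(C)C)C2(Br)C(Br)=C(Br)C1(Br)S2(=O)=O | intermediate (not isolated)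
8 | 1,2,3,4-tetrabromo-5-(2-methoxyphenoxy)-6,6-bis(trimethylsilyloxy)cyclohexa-1,3-diene (racemic; stereocentre erased in the same step) | COc1ccccc1OC1C(Br)=C(Br)C(Br)=C(Br)C1(O[Si](C)(C)C)O[Si](C)(C)C | intermediate (not isolated)
9 | [2,3,4,5-tetrabromo-6-(2-methoxyphenoxy)phenoxy]trimethylsilane | COc1ccccc1Oc1c(O[Si](C)(C)C)c(Br)c(Br)c(Br)c1Br | intermediate
10 | dibromo{2-[2,3,4,5-tetrabromo-6-(dibromoboryloxy)phenoxy]phenoxy}borane | BrB(Br)Oc1ccccc1Oc1c(OB(Br)Br)c(Br)c(Br)c(Br)c1Br | intermediate (not isolated)
11 | 3,4,5,6-tetrabromo-2-(2-hydroxyphenoxy)phenol | Oc1ccccc1Oc1c(O)c(Br)c(Br)c(Br)c1Br | intermediate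
12 | 3,4,5,6-tetrabromo-2-(5-bromo-2-hydroxyphenoxy)phenol | Oc1ccc(Br)cc1Oc1c(O)c(Br)c(Br)c(Br)c1Br | intermediate (not isolated)
13 | 3,4,5,6-tetrabromo-2-(3,5-dibromo-2-hydroxyphenoxy)phenol | Oc1c(Br)cc(Br)cc1Oc1c(O)c(Br)c(Br)c(Br)c1Br | target

Total step count: 5. Longest linear sequence: 4 steps (1 → 3 → 9 → 11 → 13, or 4 → 6 → 9 → 11 → 13); the two one-step branches converge in step 3.

Steps most likely to fail

Step 3. Conjugate addition of the very nucleophilic ketene acetal to the sulfone with loss of bromide (vinylic substitution), silyl transfer, or decay of the sulfone before it engages the hindered trisubstituted alkene may outrun the cycloaddition. The fallback gives up the ring construction and makes the diaryl ether bond instead. It sets out from none of the numbered compounds, since 3 and 6 are replaced by commercial 3,4,5,6-tetrabromocatechol and 2-iodoanisole, and it comes back to the route at compound 11. 2-Iodoanisole would be converted in one pot (mCPBA, TsOH, MeCN, then 1,3,5-trimethoxybenzene) into (2-methoxyphenyl)(2,4,6-trimethoxyphenyl)iodonium tosylate F1. Metal-free O-arylation of excess tetrabromocatechol with F1 (K2CO3, MeCN, rt to 50 °C) should transfer the 2-methoxyphenyl group selectively and give 3,4,5,6-tetrabromo-2-(2-methoxyphenoxy)phenol F2. The two catechol hydroxyls are equivalent, so only one mono-ether can form. BBr3 demethylation of F2 under the conditions of step 4 then gives 11.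

Step 2. Incomplete second deprotonation of the poorly soluble lithium carboxylate, competing C-silylation, or hydrolysis of the ketene acetal during isolation may give impure dienophile. The fallback sets out from compound 4 and comes back at compound 6. Acid 4 would first be silylated with hexamethyldisilazane (cat. TMSCl, 60 °C) and distilled to give trimethylsilyl (2-methoxyphenoxy)acetate F3. This neutral, soluble ester then needs only one deprotonation (LDA, 1.1 equiv, THF, −78 °C, TMSCl present as internal quench) to give 6.

Step 5. Bromination may leak to the position para to the ether oxygen, run on to a tribromide, or be accompanied by oxidation of the electron-rich ring when both brominations are forced in one pot on the free phenol. The fallback sets out from compound 9 and comes back at compound 12. It splits the two brominations around the deprotection so that each is steered by a different oxygen. Silyl ether 9 would be monobrominated para to the methoxy group (NBS, 1.05 equiv, MeCN, 0 °C → rt, aqueous work-up with loss of the silyl group) to give 3,4,5,6-tetrabromo-2-(5-bromo-2-methoxyphenoxy)phenol F4, which can be purified. BBr3 demethylation of F4 gives 12 as an isolated compound. A single ortho-bromination of 12 (Br2, 1.0 equiv, AcOH, rt) at the only remaining position activated by the hydroxyl then gives 13.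

Further compounds
F1 | step 3 | (2-methoxyphenyl)(2,4,6-trimethoxyphenyl)iodonium tosylate | COc1ccccc1[I+]c1c(OC)cc(OC)cc1OC.Cc1ccc(cc1)S(=O)(=O)[O-]
F2 | step 3 | 3,4,5,6-tetrabromo-2-(2-methoxyphenoxy)phenol | COc1ccccc1Oc1c(O)c(Br)c(Br)c(Br)c1Br
F3 | step 2 | trimethylsilyl (2-methoxyphenoxy)acetate | COc1ccccc1OCC(=O)O[Si](C)(C)C
F4 | step 5 | 3,4,5,6-tetrabromo-2-(5-bromo-2-methoxyphenoxy)phenol | COc1ccc(Br)cc1Oc1c(O)c(Br)c(Br)c(Br)c1Br
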